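The constants stand for no real mixture.

The easy step is the opening of starting material to open intermediate: the reckoning takes it as balanced and runs on what it leaves free.

    open intermediate + second intermediate → target (k1 = 0.0089 /M/s, Ea1 = 75.0 kJ/mol)
    starting material ⇌ open intermediate (K2 = 0.39, k2 = 0.0056 /s, Ea2 = 82.0 kJ/mol, ΔH2 = −22.0 kJ/mol)
    open intermediate + capture agent → trapped intermediate (k3 = 3.9 × 10⁻⁴ /M/s, Ea3 = 74.0 kJ/mol)
    partner → second intermediate (k4 = 9.6 × 10⁻⁴ /s, Ea4 = 86.0 kJ/mol)
    open intermediate → side product (k5 = 5.8 × 10⁻⁴ /s, Ea5 = 82.0 kJ/mol)
    (constants at 35 °C)

in all of them: capture agent 0.0900 M; time 3.0 h

|  | starting material | partner | temperature | remark |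
|---|---|---|---|---|
| alder | 0.30 M | 0.270 M (fed, over 8.0 min) | 35 °C | all else is in the flask from the start; the feed brings no volume worth counting |
| cedar | 0.30 M | 0.270 M | 35 °C | everything together at the start |
| elm | 0.30 M | 0.270 M (fed, over 80 min) |  | the addition at −5 °C, then warmed to 35 °C; the feed brings no volume worth counting |
| ash | 0.30 M (fed, over 80 min) | 0.270 M | 35 °C | all else is in the flask from the start; the feed brings no volume worth counting |

* which flask leads in amount of side product, in percent of the starting material charged ("all alike" within 1.5 percentage points) (alder / cedar / elm / ash / all alike)
* how much side product is there at the end, in percent of the starting material charged: alder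
* how much side product is there at the end, in percent of the starting material charged: cedar
* how much side product is there at the end, in percent of the starting material charged: elm
* how much side product is there at the end, in percent of the starting material charged: ash

- all constants are for 35 °C and move with temperature by the activation energies and enthalpies

**Quick opening.** At 35 °C, starting material and open intermediate relax together with a half-life of 0.579 min, far shorter than the 0.33 h half-life of the open intermediate's leak to side product. So the pair holds its ratio 0.39. Both exits draw on the same open intermediate, so its level cancels in the ratio of their rates.

**Two times.** The leak alone takes a mean time τ_L, the inverse of its constant, of 28.7 min. Second intermediate at the full partner charge C would capture open intermediate in τ_C = 6.94 min, so τ_L/τ_C is 4.14. The times are equal at the break-even level J_b, the leak constant over the target constant, 0.0652 M. Second intermediate at level J gives J/J_b target per side product, a selectivity factor.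

**Own reckoning.** Suppose second intermediate stands ready in full and the starting material ends as target or side product. Integrating J_b/J as J falls gives side product V = J_b ln(C/J_end), with J_end = C − A + V for a charge A of starting material. Trying J_end = J_b gives 0.0926 M, or 30.9 % of the charge. That returns J_end = 0.0626 M, close to J_b, so the trial stands.

Ash comes close to this case, since the partner's half-life of 0.20 h is shorter than the 80 min feed of starting material. In cedar, starting material opens with a forward half-life of 2.1 min, faster than partner converts, so cedar should lie above ash by an unreckoned amount. Alder, with its 8.0 min feed of partner, should lie higher still. Elm's cold addition moves the constants and stays outside this reckoning.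

**Forecast.** The forecast gave 39 % for alder, 37 % for cedar, 34.5 % for elm and 33 % for ash, naming alder, on the ground that “delaying the partner (alder) gives the leak slightly more head start”; its ash figure is higher than the 30.9 % reckoned here.

**Result.** Alder leads with 38.5 %, then cedar 36.8 %, elm 34.4 % and ash 29.9 %, against the reckoned 30.9 %. In ash at 3.00 h, second intermediate stands at 0.0761 M, which is 1.17 times J_b, and the target path uses open intermediate 1.2 times as fast as the leak. The neighbour of ash charged with 0.068 M of partner has a whole charge of 1.04 times J_b, and its second intermediate ends at 0.00561 M. The same integral gives 54.2 % there, and that flask holds 57.6 % side product against 20.8 % target.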